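**Retrosynthetic overview**

1. Numbering used throughout (chamigrane): ring B = C1–C5 (C1=C2, C3=C15HBr), spiro atom C6, ring A = C7–C11 (C7 = C(CH3)(OH), C9 = CHBr, C11 = C(CH3)2).
2. Late disconnections: O7–Si cleavage; C3=C15 by Wittig bromomethylenation of a C3 enone; C9–Br by inversion of an axial C9 alcohol; the C1=C2–C3=O enone from a ring-B vinylogous ester (C1 carbonyl, C3–OEt) by reduction and hydrolysis.
3. Key disconnection: ring A is opened at C6–C7 and C10–C11 in one retro-[4+2] step. This gives the tetrasubstituted exocyclic enone 6 (C6=C11, ring B intact) and the bis-silyl dienol ether 9 of acetylacetone (C7–C8–C9–C10 plus the C7 methyl).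
4. Enabling feature: ring A carries oxygen-level functions on C7 and C9 in a 1,3-relationship (the acetylacetone pattern), and ring B is unsaturated at C1, the atom next to spiro C6. With C1 as a carbonyl, C11 is an electrophilic β-carbon and C6 a latent enolate carbon, which matches the nucleophilic C10 and electrophilic C7 termini of the diene.
5. Ring order: ring B is bought (3-ethoxycyclohex-2-en-1-one) and ring A is closed on it in the key step, where the three contiguous fully substituted carbons C7, C6, C11 and both stereocentres C6 and C7 arise.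

Key step: step 4

Remark: compound 7 is taken to be the commercial silyl-transfer reagent derived from acetylacetone, as its (3Z) isomer; otherwise it is one silylation step from acetylacetone.

**Route**

Step 1
Reactants: 1 3-ethoxycyclohex-2-en-1-one; 2 acetone
Product: 4 rac-3-ethoxy-6-(2-hydroxypropan-2-yl)cyclohex-2-en-1-one, via lithium enolate 3 (not isolated)
Conditions: LiN(i-Pr)2, THF, −78 °C; acetone; AcOH quench at −78 °C
Reagents that add atoms: none
Why: Kinetic deprotonation of the vinylogous ester takes place at C6 (the α′ carbon, as in Stork–Danheiser alkylations) and the lithium enolate adds to acetone in a directed aldol addition; the new stereocentre is racemic and is erased in step 2.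

Step 2
Reactants: 4 rac-3-ethoxy-6-(2-hydroxypropan-2-yl)cyclohex-2-en-1-one
Product: 6 3-ethoxy-6-(propan-2-ylidene)cyclohex-2-en-1-one, via mesylate 5 (not isolated)
Conditions: MsCl, Et3N, CH2Cl2, 0 °C; then DBU, 0 °C → rt
Reagents that add atoms: none
Why: Mesylation of the tertiary β-hydroxy ketone followed by E1cB elimination through the C6 enolate should give the conjugated tetrasubstituted exocyclic enone (the 3-ethoxy analogue of piperitenone), and DBU brings any isopropenyl isomer into conjugation.

Step 3
Reactants: 7 (3Z)-4-[(tert-butyldimethylsilyl)oxy]pent-3-en-2-one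
Product: 9 (3Z)-4-[(tert-butyldimethylsilyl)oxy]-2-[(trimethylsilyl)oxy]penta-1,3-diene, via lithium dienolate 8 (not isolated)
Conditions: LiN(i-Pr)2, THF, −78 °C; Me3SiCl, −78 → 0 °C
Reagents that add atoms: chlorotrimethylsilane, C[Si](C)(C)Cl
Why: Kinetic deprotonation of the acetyl methyl (α′ position of the β-silyloxy enone) and O-silylation of the cross-conjugated enolate give the 1,3-bis(silyloxy)diene with the (3Z) geometry retained.

Step 4
Reactants: 6 3-ethoxy-6-(propan-2-ylidene)cyclohex-2-en-1-one; 9 (3Z)-4-[(tert-butyldimethylsilyl)oxy]-2-[(trimethylsilyl)oxy]penta-1,3-diene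
Product: 11 (6S,7S)-7-[(tert-butyldimethylsilyl)oxy]-3-ethoxy-7,11,11-trimethylspiro[5.5]undec-2-ene-1,9-dione, via silyl enol ether cycloadduct 10 (not isolated)
Conditions: (S,S)-imidodiphosphorimidate acid HN[P(=NSO2CF3)(O2C20H10Ar2)]2 built on two (S)-3,3′-diaryl-1,1′-binaphthalene-2,2′-diolate units, Ar = 3,5-(CF3)2C6H3 (3 mol %), toluene, −60 → −20 °C; then 0.5 M aqueous citric acid, THF, 0 °C
Reagents that add atoms: none
Why: Proposed new method: the strong chiral acid is silylated in situ by a small part of the diene and the resulting silylium–imidodiphosphorimidate ion pair O-silylates the C1 carbonyl of 6, so that the terminal CH2 of 9 (C10) adds to the only donor-free β-carbon (C11) in a vinylogous Mukaiyama–Michael step and the ring-B silyl enol ether carbon C6 then closes onto the cationic C7 terminus, a stepwise double Michael equivalent of a Diels–Alder reaction; the closest known reactions are the silyl triflimide- and AlBr3/AlMe3-catalysed Diels–Alder reactions of hindered 2-silyloxydienes with β,β-disubstituted enones and the imidodiphosphorimidate-catalysed spirocyclising Diels–Alder reactions of exocyclic enones and Mukaiyama–Michael additions, none of which has been shown for a tetrasubstituted exocyclic enone with a 1,3-bis(silyloxy)diene under chiral counteranion control. Ring A is closed as the six-membered ring of the formal [4+2] addition, its second bond forming in a 6-(enolexo)-endo-trig closure. The relative configuration of C6 and C7 should follow from an endo arrangement of the C1 carbonyl unit over the diene together with the (3Z) diene geometry, which keeps the smaller silyloxy group inside and the C7 methyl outside, so that the methyl ends cis to C1 and the C7 oxygen cis to C5. The absolute configuration is set by the confined chiral counteranion paired with the cationic intermediate during ring closure, and the catalyst antipode that leads to (6S,7S) has to be fixed in the first experiment. The step needs regioselectivity for C11 over the ethoxy-bearing C3 and for [4+2] over [3+3] annulation, which the substrate secures because C11 is the terminus of an s-cis exocyclic enone without a donor substituent while C3 is deactivated by its ethoxy group, and because after the first bond the C1 carbonyl is masked as a silyl enol ether so that the central diene carbon C8 finds no electrophile. Mild acid then hydrolyses the C9 trimethylsilyl enol ether to the ketone while the tertiary tert-butyldimethylsilyl ether should survive.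

Step 5
Reactants: 11 (6S,7S)-7-[(tert-butyldimethylsilyl)oxy]-3-ethoxy-7,11,11-trimethylspiro[5.5]undec-2-ene-1,9-dione
Product: 12 (6S,7S,9S)-7-[(tert-butyldimethylsilyl)oxy]-3-ethoxy-9-hydroxy-7,11,11-trimethylspiro[5.5]undec-2-en-1-one
Conditions: LiBH(s-Bu)3, THF, −78 °C; AcOH quench at −78 °C
Reagents that add atoms: none
Why: Substrate-controlled ketone reduction in which the axial face of C9 is screened by the syn-axial C7 silyloxy group and the axial C11 methyl (chair with the C7 methyl equatorial), so that the bulky hydride attacks equatorially and should give the axial (9S) alcohol cis to the C7 oxygen; the vinylogous ester carbonyl is not reduced by this reagent at −78 °C and the cold quench avoids silyl migration.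

Step 6
Reactants: 12 (6S,7S,9S)-7-[(tert-butyldimethylsilyl)oxy]-3-ethoxy-9-hydroxy-7,11,11-trimethylspiro[5.5]undec-2-en-1-one
Product: 14 (6S,7S,9S)-7-[(tert-butyldimethylsilyl)oxy]-9-hydroxy-7,11,11-trimethylspiro[5.5]undec-1-en-3-one, via C1 allylic alcohol 13 (not isolated)
Conditions: i-Bu2AlH (2.5 equiv), CH2Cl2, −78 °C; then 1 M HCl, THF, 0 °C
Reagents that add atoms: water, O
Why: Stork–Danheiser transposition, in which 1,2-reduction of the vinylogous ester carbonyl C1 and acid-promoted loss of the C1 hydroxyl with hydrolysis of the C3 enol ether give the C1=C2–C3=O enone; because C6 is quaternary the alkene can only form on the C1 arm, the arm cis to the C7 methyl.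

Step 7
Reactants: 14 (6S,7S,9S)-7-[(tert-butyldimethylsilyl)oxy]-9-hydroxy-7,11,11-trimethylspiro[5.5]undec-1-en-3-one
Product: 16 (6S,7S,9R)-9-bromo-7-[(tert-butyldimethylsilyl)oxy]-7,11,11-trimethylspiro[5.5]undec-1-en-3-one, via C9 triflate 15 (not isolated)
Conditions: Tf2O, 2,6-lutidine, CH2Cl2, −78 °C; then Bu4NBr, −78 → 0 °C
Reagents that add atoms: tetrabutylammonium bromide, CCCC[N+](CCCC)(CCCC)CCCC.[Br-]
Why: SN2 displacement of the axial secondary triflate by the weakly basic bromide ion should proceed with inversion from the open equatorial side and give the equatorial (9R) bromide trans to the C7 oxygen, while the cis C7 silyl ether cannot participate.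

Step 8
Reactants: 16 (6S,7S,9R)-9-bromo-7-[(tert-butyldimethylsilyl)oxy]-7,11,11-trimethylspiro[5.5]undec-1-en-3-one
Product: 17 {[(3E,6S,7S,9R)-9-bromo-3-(bromomethylidene)-7,11,11-trimethylspiro[5.5]undec-1-en-7-yl]oxy}(tert-butyl)dimethylsilane
Conditions: [Ph3PCH2Br]Br, NaN(SiMe3)2, THF, −78 °C; then 16, −78 °C → rt
Reagents that add atoms: (bromomethyl)triphenylphosphonium bromide, BrC[P+](c1ccccc1)(c1ccccc1)c1ccccc1.[Br-]
Why: Wittig olefination of the unhindered C3 carbonyl with bromomethylidenetriphenylphosphorane; by analogy with the cis-selectivity of halomethylene ylides the bromine is expected to be placed preferentially syn to the bulkier sp3 C4 methylene and not to the planar C2 methine, which is the (E) isomer, and any (Z) isomer would be removed by chromatography.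

Step 9
Reactants: 17 {[(3E,6S,7S,9R)-9-bromo-3-(bromomethylidene)-7,11,11-trimethylspiro[5.5]undec-1-en-7-yl]oxy}(tert-butyl)dimethylsilane
Product: 18 (3E,6S,7S,9R)-9-bromo-3-(bromomethylidene)-7,11,11-trimethylspiro[5.5]undec-1-en-7-ol
Conditions: HF·pyridine, pyridine, THF, 0 °C → rt
Reagents that add atoms: none
Why: Fluoride-driven cleavage of the tertiary silyl ether; the equatorial C9 bromide has no antiperiplanar hydrogen in the locked chair and the dienyl bromide is inert to this reagent, so the target should be released unchanged.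

**Compound list**

1 | 3-ethoxycyclohex-2-en-1-one | CCOC1=CC(=O)CCC1 | starting material
2 | acetone | CC(C)=O | starting material
3 | lithium 5-ethoxycyclohexa-1,5-dien-1-olate (kinetic enolate of 1) | [Li]OC1=CCCC(OCC)=C1 | intermediate
4 | rac-3-ethoxy-6-(2-hydroxypropan-2-yl)cyclohex-2-en-1-one | CCOC1=CC(=O)C(CC1)C(C)(C)O | intermediate
5 | rac-2-(4-ethoxy-2-oxocyclohex-3-en-1-yl)propan-2-yl methanesulfonate | CCOC1=CC(=O)C(CC1)C(C)(C)OS(C)(=O)=O | intermediate
6 | 3-ethoxy-6-(propan-2-ylidene)cyclohex-2-en-1-one | CCOC1=CC(=O)C(=C(C)C)CC1 | intermediate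
7 | (3Z)-4-[(tert-butyldimethylsilyl)oxy]pent-3-en-2-one | C/C(O[Si](C)(C)C(C)(C)C)=C/C(C)=O | starting material
8 | lithium (3Z)-4-[(tert-butyldimethylsilyl)oxy]penta-1,3-dien-2-olate | C/C(O[Si](C)(C)C(C)(C)C)=C/C(=C)O[Li] | intermediate
9 | (3Z)-4-[(tert-butyldimethylsilyl)oxy]-2-[(trimethylsilyl)oxy]penta-1,3-diene | C/C(O[Si](C)(C)C(C)(C)C)=C/C(=C)O[Si](C)(C)C | intermediate
10 | (6S,7S)-7-[(tert-butyldimethylsilyl)oxy]-3-ethoxy-7,11,11-trimethyl-9-[(trimethylsilyl)oxy]spiro[5.5]undeca-2,8-dien-1-one | CC1(C)CC(O[Si](C)(C)C)=C[C@](C)(O[Si](C)(C)C(C)(C)C)[C@@]12C(=O)C=C(OCC)CC2 | intermediate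
11 | (6S,7S)-7-[(tert-butyldimethylsilyl)oxy]-3-ethoxy-7,11,11-trimethylspiro[5.5]undec-2-ene-1,9-dione | CC1(C)CC(=O)C[C@](C)(O[Si](C)(C)C(C)(C)C)[C@@]12C(=O)C=C(OCC)CC2 | intermediate
12 | (6S,7S,9S)-7-[(tert-butyldimethylsilyl)oxy]-3-ethoxy-9-hydroxy-7,11,11-trimethylspiro[5.5]undec-2-en-1-one | CC1(C)C[C@H](O)C[C@](C)(O[Si](C)(C)C(C)(C)C)[C@@]12C(=O)C=C(OCC)CC2 | intermediate
13 | (6R,7S,9S)-7-[(tert-butyldimethylsilyl)oxy]-3-ethoxy-7,11,11-trimethylspiro[5.5]undec-2-ene-1,9-diol, C1 epimers (spiro centre unchanged in space, descriptor changed by priorities) | CC1(C)C[C@H](O)C[C@](C)(O[Si](C)(C)C(C)(C)C)[C@@]12C(O)C=C(OCC)CC2 | intermediate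
14 | (6S,7S,9S)-7-[(tert-butyldimethylsilyl)oxy]-9-hydroxy-7,11,11-trimethylspiro[5.5]undec-1-en-3-one | CC1(C)C[C@H](O)C[C@](C)(O[Si](C)(C)C(C)(C)C)[C@@]12C=CC(=O)CC2 | intermediate
15 | (6S,7S,9S)-7-[(tert-butyldimethylsilyl)oxy]-7,11,11-trimethyl-3-oxospiro[5.5]undec-1-en-9-yl trifluoromethanesulfonate | CC1(C)C[C@H](OS(=O)(=O)C(F)(F)F)C[C@](C)(O[Si](C)(C)C(C)(C)C)[C@@]12C=CC(=O)CC2 | intermediate
16 | (6S,7S,9R)-9-bromo-7-[(tert-butyldimethylsilyl)oxy]-7,11,11-trimethylspiro[5.5]undec-1-en-3-one | CC1(C)C[C@@H](Br)C[C@](C)(O[Si](C)(C)C(C)(C)C)[C@@]12C=CC(=O)CC2 | intermediate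
17 | {[(3E,6S,7S,9R)-9-bromo-3-(bromomethylidene)-7,11,11-trimethylspiro[5.5]undec-1-en-7-yl]oxy}(tert-butyl)dimethylsilane | CC1(C)C[C@@H](Br)C[C@](C)(O[Si](C)(C)C(C)(C)C)[C@@]12C=C/C(=C/Br)CC2 | intermediate
18 | (3E,6S,7S,9R)-9-bromo-3-(bromomethylidene)-7,11,11-trimethylspiro[5.5]undec-1-en-7-ol | CC1(C)C[C@@H](Br)C[C@](C)(O)[C@@]12C=C/C(=C/Br)CC2 | target

**Step count and risks**

Total step count: 9. Longest linear sequence: 8 steps (steps 1, 2, 4, 5, 6, 7, 8, 9).

Steps most likely to fail:

Step 4 (carries the label). The O-silylated vinylogous ester may be too weak an electrophile at the fully substituted C11, the diene may attack C3 with loss of the ethoxy group, the sequence may stop after the first C–C bond, or the ring closure may show poor enantiofacial discrimination. The fallback uses known chemistry and gives up catalyst control. It sets out from 6 and 9 and runs the annulation under the established achiral conditions for Diels–Alder reactions of hindered silyloxydienes with β,β-disubstituted enones (HN(SO2CF3)2 as precatalyst of Me3SiN(SO2CF3)2, CH2Cl2, −40 °C, or AlBr3/AlMe3 in toluene/CH2Cl2). This should give the racemate, that is 10 together with the (6R,7R)-enantiomer of 10 F1. The same citric acid hydrolysis gives 11 together with the (6R,7R)-enantiomer of 11 F2. Preparative chromatography on a chiral stationary phase with supercritical CO2 resolves the pair, and the fallback comes back to the route at 11.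

Step 8. The oxaphosphetane may form with poor geometric selectivity, so that the (Z)-bromomethylidene isomer is produced as well, or the ylide may enolise the enone. The fallback sets the geometry in a separate, catalyst-controlled operation. It sets out from 16, which undergoes Ramirez olefination (CBr4, PPh3, CH2Cl2, 0 °C → rt) to {[(6S,7S,9R)-9-bromo-3-(dibromomethylidene)-7,11,11-trimethylspiro[5.5]undec-1-en-7-yl]oxy}(tert-butyl)dimethylsilane F3. Selective hydrodebromination with Bu3SnH and zerovalent palladium, Pd(PPh3)4 (toluene, rt), follows. Oxidative addition should take place at the less hindered C–Br bond, the one syn to the planar C2–H, as in the known selective reduction of 1,1-dibromoalkenes. This leaves the bromine syn to C4, and the fallback comes back to the route at 17.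

Step 7. The axial triflate may undergo E2 elimination or ionisation faster than substitution, or the enone oxygen may be triflated. The fallback moves the halogenation to the end and changes the activation mode. It sets out from 14, which is first taken through the Wittig bromomethylenation of step 8 to (3E,6S,7S,9S)-3-(bromomethylidene)-7-[(tert-butyldimethylsilyl)oxy]-7,11,11-trimethylspiro[5.5]undec-1-en-9-ol F4. HF·pyridine then removes the silyl group to give (3E,6S,7S,9S)-3-(bromomethylidene)-7,11,11-trimethylspiro[5.5]undec-1-ene-7,9-diol F5. Appel bromination (PPh3, CBr4, CH2Cl2, 0 °C) should then convert only the secondary alcohol, through its alkoxyphosphonium ion or the dioxaphosphorane spanning the two syn-axial oxygens, which bromide opens at C9 with inversion. The tertiary C7 hydroxyl is cis to the leaving group and can neither be displaced nor close an oxetane. The fallback comes back to the route at 18.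

Further compounds
F1 | step 4 | (6R,7R)-7-[(tert-butyldimethylsilyl)oxy]-3-ethoxy-7,11,11-trimethyl-9-[(trimethylsilyl)oxy]spiro[5.5]undeca-2,8-dien-1-one | CC1(C)CC(O[Si](C)(C)C)=C[C@@](C)(O[Si](C)(C)C(C)(C)C)[C@]12C(=O)C=C(OCC)CC2
F2 | step 4 | (6R,7R)-7-[(tert-butyldimethylsilyl)oxy]-3-ethoxy-7,11,11-trimethylspiro[5.5]undec-2-ene-1,9-dione | CC1(C)CC(=O)C[C@@](C)(O[Si](C)(C)C(C)(C)C)[C@]12C(=O)C=C(OCC)CC2
F3 | step 8 | {[(6S,7S,9R)-9-bromo-3-(dibromomethylidene)-7,11,11-trimethylspiro[5.5]undec-1-en-7-yl]oxy}(tert-butyl)dimethylsilane | CC1(C)C[C@@H](Br)C[C@](C)(O[Si](C)(C)C(C)(C)C)[C@@]12C=CC(=C(Br)Br)CC2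
F4 | step 7 | (3E,6S,7S,9S)-3-(bromomethylidene)-7-[(tert-butyldimethylsilyl)oxy]-7,11,11-trimethylspiro[5.5]undec-1-en-9-ol | CC1(C)C[C@H](O)C[C@](C)(O[Si](C)(C)C(C)(C)C)[C@@]12C=C/C(=C/Br)CC2
F5 | step 7 | (3E,6S,7S,9S)-3-(bromomethylidene)-7,11,11-trimethylspiro[5.5]undec-1-ene-7,9-diol | CC1(C)C[C@H](O)C[C@](C)(O)[C@@]12C=C/C(=C/Br)CC2
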